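**Remark on the chemistry and the numbering.** The name is read as mulberrofuran L, the structure of the SMILES. "Geranyl" stands for (2E)-3,7-dimethylocta-2,6-dien-1-yl (chain atoms C1' to C8') and MOM for methoxymethyl. The benzofuran is numbered O1, C2, C3, C3a, C4 to C7, C7a; ring A is the benzo ring, ring B the furan, ring C the dihydroxyphenyl ring (C1'' to C6'').

**Compound numbers:** 1 resorcinol; 2 its bis-MOM ether; 3 geranyl bromide; 4 aryllithium from 2; 5 2-geranyl bis-MOM ether; 6 aryllithium from 5; 7 bis-MOM aldehyde; 8 hydroxy aldehyde; 9 ethyl bromoacetate; 10 aryloxyacetate; 11 hydroxydihydrobenzofuran ester; 12 benzofuran ester; 13 acetylacetone; 14 its dianion; 15 triketone; 16 cyclic aldol; 17 MOM-protected resorcinol; 18 target.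

## Analysis of the target

Mulberrofuran L is a 2-arylbenzofuran: benzo ring A (C3a, C4 to C7, C7a) is fused to furan ring B (O1, C2, C3), and C2 carries ring C, a 3,5-dihydroxyphenyl group bonded through C1''. Ring A bears a hydroxyl at C6 and a geranyl chain at C7, the position wedged between the C6 oxygen and the ring oxygen at C7a. There is no stereocentre; the one stereochemical element is the E geometry of the C2'=C3' double bond, which comes with geranyl bromide and only has to be kept. The sensitive groups are the two trisubstituted olefins and the three phenols: protonation of an olefin starts cation chemistry (the C6 hydroxyl sits where it can close a chroman onto C3'), and the phenols are easily oxidised once ionised. The difficulty is therefore one of regiochemistry and chemoselectivity: the geranyl group must reach the most crowded carbon of ring A with linear connectivity, and the rest must be assembled without strong acid, oxidants or reagents that add to olefins. The feature that carries the strategy is the pattern of ring C: C1'' is bonded to carbon (C2 of ring B), C3'' and C5'' to oxygen, and C2'', C4'' and C6'' to hydrogen. This is the pattern of a hexane-1,3,5-trione folded onto itself, so ring C can be grown from an open chain on a finished 7-geranylbenzofuran, with its two hydroxyls arriving free.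

## Retrosynthetic reasoning

**18 to 17.** The last bond cut is the O–CH2 bond of the acetal on the C6 oxygen. One protecting group cannot be avoided: this oxygen must stay inert while the neighbouring C7a oxygen is alkylated, and earlier it must direct two metalations. Unmasking last means the acid-sensitive pair of free C6 hydroxyl and C2'=C3' olefin exists only in the final compound. The forward reaction must be an acetal solvolysis too mild to protonate the olefins.

**17 to 15 (key disconnection).** Ring C is opened at C1''–C2'' and its two hydroxyls are returned to carbonyls, giving the open chain 15. The cut is made here because the chain then has its ketone next to the benzofuran as C1 and its methyl group as C6, the electrophile and nucleophile of an aldol at the two chain ends. Three things are gained: ring C needs no protecting groups, the bond between ring B and ring C is never made by a coupling, and ring C comes from a five-carbon commodity. The forward reaction must join C6 to C1 through the aldol 16 and aromatise, in preference to closure through oxygen and to cleavage of the chain.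

**15 to 12 and 13.** The chain is cut between C1 and C2. This gives an acyl donor on C2 of the benzofuran, the ester 12, and the terminal carbon of the dianion 14 of 13 as nucleophile. A cut between C3 and C4 would also work but costs a step; cutting C1–C2 builds the whole chain in one bond from an ester that the furan synthesis supplies anyway. The forward reaction must acylate 14 at its terminal carbon only once.

**12 to 8 and 9.** Ring B is cut at O1–C2 and at C2=C3. This returns the salicylaldehyde 8, whose formyl carbon becomes C3 and whose phenol oxygen becomes O1, and the two-carbon unit 9, which brings C2 together with the ester. The carbonyl carbon needed for C1 of 15 is thus built in during furan formation. The forward reaction is O-alkylation (giving 10), ring closure to 11 and dehydration; it needs the C2 hydroxyl of 8 free and the C4 oxygen blocked.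

**8 to 7 to 5.** Compound 8 comes from 7 by freeing only the oxygen next to the formyl group. Compound 7 is cut at the aryl–formyl bond, which leads to the aryllithium 6 and so to 5. In 5 the only unsubstituted positions next to an acetal oxygen are C4 and C6, and they are equivalent by symmetry, so the formylation raises no regiochemical question.

**5 to 2 and 3, and 2 to 1.** The aryl–C1' bond is cut. In 2 the hydrogen between the two acetal oxygens is the most acidic on the ring, so the aryllithium 4 forms there alone, and substitution at the primary carbon of 3 attaches the chain without touching its geometry. An electrophilic geranylation of the free diphenol would give C- and O-alkylation at several positions, and a sigmatropic route would deliver the chain reversed. Compound 2 comes from 1 by double acetal formation.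

## Alternatives that were turned down

**Alternative 1: intramolecular ester Wittig reaction closing C2=C3.**
- Disconnection: the furan C2=C3 bond, leading to the phosphonium salt A2, an ortho-acyloxybenzyl phosphonium bromide that carries the bis-silylated ring C as a benzoate on the future O1.
- Forward key step: a tertiary amine in a hot aromatic solvent forms the benzylic ylide. Its carbon (future C3) adds to the ester carbonyl (future C2), and loss of the phosphine oxide closes ring B to give A1, the tris-TBS ether of the target. Fluoride would then free the three phenols.
- For it: this closure is the most used entry into 2-arylbenzofurans, the conditions are nearly neutral and harmless to the olefins, and ring C is bought complete.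
- Against it here: A2 needs a 3-geranyl-2-hydroxybenzyl alcohol to be turned into a phosphonium salt, which means an ortho-hydroxybenzyl cation or quinone methide three atoms from the C2'=C3' olefin. A phenol squeezed between the chain and the phosphonium arm must then be acylated. Three silyl ethers are put on and taken off. The geranylated ring A piece needs the same C-geranylation between two oxygens as the chosen route, so nothing is saved there.
- Comparison: the Wittig closure is the better-precedented single step, and on that point it is stronger than the triketone aldol. The chosen strategy offers economy in its place: ring C is never protected, one acetal is the only protecting group, no benzylic cation is generated near the olefin, and the longest line should be about two steps shorter with no separate arm for ring C.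

**Alternative 2: Danheiser benzannulation building ring A around the geranyl group.**
- Disconnection: ring A is taken apart completely. The ortho-alkynylphenol A3 is traced to the enynyl diazo ketone A4 and the geranyl-substituted siloxyalkyne A5.
- Forward key step: irradiation of A4 triggers a Wolff rearrangement to a ketene conjugated with the enyne, which adds A5 in a [2+2] fashion. On heating, the four-membered ring opens and the resulting trienyl ketene closes by 6π electrocyclisation and tautomerises to A3. The polarity of the ynol ether places the geranyl group between the phenol carbon and the silyloxy carbon. A 5-endo cycloisomerisation and a triple desilylation would follow.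
- For it: the regiochemistry at crowded C7 is set by construction, with no metalation and no electrophilic substitution. On this point it is stronger than the chosen route, which depends on two directed lithiations and a selective acetal cleavage.
- Against it here: both partners are sensitive and take several steps each (A5 by ynolate homologation of a chain-extended ester, A4 by diazo transfer onto a conjugated enynone). The ketene carries a conjugated alkyne, and two further olefins per molecule are present as possible ketene acceptors. Photochemical and diazo steps scale poorly, and two steps remain after the key step.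
- Comparison: roughly twice the step count of the chosen route. The chosen strategy gives up the built-in regiocontrol, but ring A is bought as 1, and no photochemistry, diazo compound or silyl group is needed.

**Alternative 3: dienol 6π electrocyclisation of a furyl enaminone.**
- Disconnection: ring A is again the ring formed, now from a 2-arylfuran. The benzofuranol A6 is cut at C3a–C4 to the furyl enaminone A7.
- Forward key step: on heating, A7 enolises towards the furyl-bearing carbon. The triene made of the furan C3a=C7a bond, the enol C7=C6 and the enamine C5=C4 closes to form C3a–C4, and loss of the secondary amine aromatises ring A to A6. Desilylation would finish.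
- For it: the geranyl group is introduced by enolate alkylation with 3 at the carbon that becomes C7, so the regiochemical problem disappears (stronger than the chosen route on this point), and the C6 hydroxyl emerges free.
- Against it here: the closure must use a furan double bond and interrupt the furan aromaticity in the transition state, which calls for high temperature. At that temperature the furan can undergo intramolecular Diels–Alder reactions with the chain olefins and the enol can undergo ene reactions, and the geometries of both new double bonds must be right at the same time. Making A7 needs mono-alkylation of a furyl ketone at a doubly activated carbon and a regioselective aminomethylenation. Ring C must still be attached by a cross-coupling and carries two silyl ethers.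
- Comparison: at best equal in length and less well precedented at the key step. The chosen aldol is an ionic closure in which only one six-membered carbocycle can form, and it needs no pericyclic step that competes with reactions of the geranyl chain.

Key step: step 7

## Route

Step 1
Reactants: 1 resorcinol
Product: 2 1,3-bis(methoxymethoxy)benzene
Conditions: NaH, MOMCl, DMF, 0 °C → rt
Reagents that add atoms: chloromethyl methyl ether (MOMCl), COCCl
Why: Twofold O-alkylation of the sodium bis-phenoxide by the α-chloro ether (Williamson-type acetal formation) should be clean; the MOM acetals are the ortho-directing groups for steps 2 and 3 and are inert to every base used later.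

Step 2
Reactants: 2 1,3-bis(methoxymethoxy)benzene; 3 geranyl bromide
Product: 5 2-geranyl-1,3-bis(methoxymethoxy)benzene, via 2-lithio-1,3-bis(methoxymethoxy)benzene 4 (not isolated)
Conditions: n-BuLi, THF, 0 °C → rt; CuBr·SMe2 (10 mol %), 3, −30 °C → rt
Reagents that add atoms: none
Why: Directed ortho-metalation: the hydrogen at C2 lies between two acetal oxygens that both coordinate lithium, so 4 should form at that carbon only; copper-catalysed allylic substitution at the primary carbon of 3 (SN2, no allylic transposition) then makes the aryl–C1' bond and leaves the E olefin untouched.

Step 3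
Reactants: 5 2-geranyl-1,3-bis(methoxymethoxy)benzene
Product: 7 3-geranyl-2,4-bis(methoxymethoxy)benzaldehyde, via 3-geranyl-2,4-bis(methoxymethoxy)phenyllithium 6 (not isolated)
Conditions: n-BuLi, TMEDA, THF, −20 → 0 °C; DMF, 0 °C → rt; H2O
Reagents that add atoms: N,N-dimethylformamide (DMF), CN(C)C=O
Why: Second directed ortho-metalation: in the mirror-symmetric ether 5 the only free positions next to an acetal oxygen are C4 and C6, which are equivalent, so 6 is a single species, and formylation of the aryllithium by DMF (Bouveault-type) gives the aldehyde on aqueous work-up; low temperature and TMEDA-activated n-BuLi favour the oxygen-directed ring deprotonation over removal of a C1' hydrogen.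

Step 4
Reactants: 7 3-geranyl-2,4-bis(methoxymethoxy)benzaldehyde
Product: 8 3-geranyl-2-hydroxy-4-(methoxymethoxy)benzaldehyde
Conditions: HCl (cat., dilute), MeOH, 0 °C → rt, stopped at mono-cleavage
Reagents that add atoms: none
Why: Acid-catalysed transacetalisation to methanol; the acetal at C2 should go first because it is twisted out of conjugation between the formyl group and the chain, its protonation is assisted by the neighbouring carbonyl oxygen, and the phenol set free is held in a hydrogen bond to the aldehyde, whereas the C4 acetal has none of these aids.

Step 5
Reactants: 8 3-geranyl-2-hydroxy-4-(methoxymethoxy)benzaldehyde; 9 ethyl bromoacetate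
Product: 12 ethyl 7-geranyl-6-(methoxymethoxy)benzofuran-2-carboxylate, via ethyl 2-[2-formyl-6-geranyl-5-(methoxymethoxy)phenoxy]acetate 10 (not isolated), via ethyl 7-geranyl-3-hydroxy-6-(methoxymethoxy)-2,3-dihydrobenzofuran-2-carboxylate 11 (not isolated)
Conditions: K2CO3, DMF, rt then 110 °C
Reagents that add atoms: none
Why: Classical salicylaldehyde to benzofuran-2-carboxylate synthesis (Rap–Stoermer type): Williamson O-alkylation gives 10, the ester enolate adds to the ortho formyl group in a 5-(enolexo)-exo-trig aldol to give 11, and base-induced dehydration aromatises ring B; the two stereocentres of 11 are transient and need no control.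

Step 6
Reactants: 12 ethyl 7-geranyl-6-(methoxymethoxy)benzofuran-2-carboxylate; 13 acetylacetone
Product: 15 1-[7-geranyl-6-(methoxymethoxy)benzofuran-2-yl]hexane-1,3,5-trione, via dilithioacetylacetone 14 (not isolated)
Conditions: 13 (2.5 equiv), LiN(i-Pr)2 (5 equiv), THF, 0 °C; 12, 0 °C → rt; aq. AcOH, 0 °C
Reagents that add atoms: none
Why: Claisen-type C-acylation of a β-diketone dianion: the terminal carbanion of 14 is the more basic and more nucleophilic site and attacks the ester carbonyl of 12, ethoxide leaves, and the triketone is at once deprotonated by excess 14, which protects it from a second attack; the buffered acidic work-up keeps the chain open.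

Step 7
Reactants: 15 1-[7-geranyl-6-(methoxymethoxy)benzofuran-2-yl]hexane-1,3,5-trione
Product: 17 5-[7-geranyl-6-(methoxymethoxy)benzofuran-2-yl]benzene-1,3-diol, via 5-[7-geranyl-6-(methoxymethoxy)benzofuran-2-yl]-5-hydroxycyclohexane-1,3-dione 16 (not isolated)
Conditions: KOH (2 M aq.), MeOH, Ar, 25 → 50 °C, 0.01 M; AcOH to pH 5–6, 0 °C
Reagents that add atoms: none
Why: Hydroxide converts 15 into its enolates, and a small equilibrium share in which the terminal methyl carbon C6 is deprotonated (it is γ to the enolised C3/C5 unit) adds through C6 to the C1 ketone carbonyl beside the benzofuran, which forms the C1''–C2'' bond and closes ring C as the aldol 16. The closest known reaction type is the base-mediated aldol cyclisation of open-chain 1,3,5-triketones to 5-substituted resorcinols, of which the conversion of heptane-2,4,6-trione into orcinol is the parent case; the triketo-acid variant of the same folding is the one used by stilbene-forming polyketide enzymes. Ring C closes in the 6-(enolendo)-exo-trig mode: the C5=C6 enolate bond lies inside the new ring and the C1 carbonyl oxygen outside it, a geometry that the Baldwin rules for enolates allow for six-membered rings. E1cB loss of water from 16 and enolisation of the carbonyls at C3 and C5 then give the aromatic diol 17, and this aromatisation makes the sequence irreversible and draws the unfavourable methyl deprotonation forward. No stereocentre is formed, since the carbinol carbon of 16 carries two identical ring arms and ends as sp2. Regiochemistry is secured by the chain itself, because C6 onto C1 is the only carbon–carbon closure that gives a six-membered ring (all others would be four-membered). The selectivity that must be won is carbon cyclisation over oxygen cyclisation to a 2-methyl-6-aryl-4-pyranone and over hydrolytic retro-Claisen cleavage: in alkali the oxygens are ionised and their addition to C1 is reversible while the carbon closure ends in an arene, and high dilution under argon holds back intermolecular aldol reactions and oxidation of the resorcinolate. The geranyl olefins, the benzofuran and the MOM acetal are inert to aqueous base.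

Step 8
Reactants: 17 5-[7-geranyl-6-(methoxymethoxy)benzofuran-2-yl]benzene-1,3-diol
Product: 18 mulberrofuran L, 5-(7-geranyl-6-hydroxybenzofuran-2-yl)benzene-1,3-diol
Conditions: HCl (cat.), MeOH, Ar, rt → 40 °C
Reagents that add atoms: none
Why: Acid-catalysed methanolysis of the aryl methoxymethyl acetal, the formaldehyde unit being carried off by the solvent as its dimethyl acetal; dilute acid near room temperature is expected to leave the trisubstituted olefins unprotonated and the benzofuran intact.

## Compound list

1 | resorcinol | Oc1cccc(O)c1 | starting material
2 | 1,3-bis(methoxymethoxy)benzene | COCOc1cccc(OCOC)c1 | intermediate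
3 | geranyl bromide, (2E)-1-bromo-3,7-dimethylocta-2,6-diene | CC(C)=CCC/C(C)=C/CBr | starting material
4 | 2-lithio-1,3-bis(methoxymethoxy)benzene | COCOc1cccc(OCOC)c1[Li] | intermediate
5 | 2-geranyl-1,3-bis(methoxymethoxy)benzene | CC(C)=CCC/C(C)=C/Cc1c(OCOC)cccc1OCOC | intermediate
6 | 3-geranyl-2,4-bis(methoxymethoxy)phenyllithium | CC(C)=CCC/C(C)=C/Cc1c(OCOC)ccc([Li])c1OCOC | intermediate
7 | 3-geranyl-2,4-bis(methoxymethoxy)benzaldehyde | CC(C)=CCC/C(C)=C/Cc1c(OCOC)ccc(C=O)c1OCOC | intermediate
8 | 3-geranyl-2-hydroxy-4-(methoxymethoxy)benzaldehyde | CC(C)=CCC/C(C)=C/Cc1c(OCOC)ccc(C=O)c1O | intermediate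
9 | ethyl bromoacetate | CCOC(=O)CBr | starting material
10 | ethyl 2-[2-formyl-6-geranyl-5-(methoxymethoxy)phenoxy]acetate | CC(C)=CCC/C(C)=C/Cc1c(OCOC)ccc(C=O)c1OCC(=O)OCC | intermediate
11 | ethyl 7-geranyl-3-hydroxy-6-(methoxymethoxy)-2,3-dihydrobenzofuran-2-carboxylate (diastereomer mixture, racemic; both centres lost on dehydration) | CC(C)=CCC/C(C)=C/Cc1c(OCOC)ccc2C(O)C(C(=O)OCC)Oc12 | intermediate
12 | ethyl 7-geranyl-6-(methoxymethoxy)benzofuran-2-carboxylate | CC(C)=CCC/C(C)=C/Cc1c(OCOC)ccc2cc(C(=O)OCC)oc12 | intermediate
13 | acetylacetone (pentane-2,4-dione) | CC(=O)CC(C)=O | starting material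
14 | dilithioacetylacetone (1,3-dianion of pentane-2,4-dione, drawn as the dienolate) | [Li]OC(=C)C=C(C)O[Li] | intermediate
15 | 1-[7-geranyl-6-(methoxymethoxy)benzofuran-2-yl]hexane-1,3,5-trione | CC(C)=CCC/C(C)=C/Cc1c(OCOC)ccc2cc(C(=O)CC(=O)CC(C)=O)oc12 | intermediate
16 | 5-[7-geranyl-6-(methoxymethoxy)benzofuran-2-yl]-5-hydroxycyclohexane-1,3-dione | CC(C)=CCC/C(C)=C/Cc1c(OCOC)ccc2cc(C3(O)CC(=O)CC(=O)C3)oc12 | intermediate
17 | 5-[7-geranyl-6-(methoxymethoxy)benzofuran-2-yl]benzene-1,3-diol | CC(C)=CCC/C(C)=C/Cc1c(OCOC)ccc2cc(-c3cc(O)cc(O)c3)oc12 | intermediate
18 | mulberrofuran L, 5-(7-geranyl-6-hydroxybenzofuran-2-yl)benzene-1,3-diol | CC(C)=CCC/C(C)=C/Cc1c(O)ccc2cc(-c3cc(O)cc(O)c3)oc12 | target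

## Step count and least certain steps

Total step count: 8. Longest linear sequence: 8 steps, from resorcinol 1; compounds 3, 9 and 13 are bought and enter directly.

**Step 7 (key step).** The most likely failure is that hydroxide cleaves the β-dicarbonyl units (retro-Claisen) faster than the weakly acidic methyl group is deprotonated and adds to C1. C1 is a ketone conjugated with the benzofuran and less electrophilic than the acetyl carbonyl of the parent case. A second failure is closure through oxygen to the pyranone during acidification. Fallback, from 15 back to 17: the trianion of 15 (LiN(i-Pr)2, 3.5 equiv, THF, 0 °C) is carboxylated with CO2 at the terminal carbon to give 7-[7-geranyl-6-(methoxymethoxy)benzofuran-2-yl]-3,5,7-trioxoheptanoic acid F1. Its nucleophilic carbon is now a methylene between a ketone and a carboxylate, which enolises in a mild aqueous buffer (pH 8–9), so the aldol onto the aryl ketone should proceed without strong hydroxide and give 6-[7-geranyl-6-(methoxymethoxy)benzofuran-2-yl]-2,4-dihydroxybenzoic acid F2. Warming F2 in DMF (about 110 °C) should expel CO2 by ipso-protonation of the electron-rich ring and deliver 17.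

**Step 3.** The base may remove a hydrogen from C1', which is both benzylic and allylic, instead of the ring hydrogen. That would divert the electrophile to the chain or move the C2'=C3' double bond into conjugation. Fallback, from 2 back to 7: bromination of 2 (NBS, MeCN, 0 °C) gives 1-bromo-2,4-bis(methoxymethoxy)benzene F3. Deprotonation between the two acetal oxygens with LiN(i-Pr)2 (−78 °C), CuBr·SMe2 and 3 give 1-bromo-3-geranyl-2,4-bis(methoxymethoxy)benzene F4. Bromine–lithium exchange (n-BuLi, −78 °C), which is far faster than any C–H removal, followed by DMF then gives 7.

**Step 4.** The rate difference between the two acetals may be too small, so that both are lost or mixtures result, and long exposure to acid invites ring closure of the freed phenol onto the chain. Fallback, from 7 back to 8: both acetals are removed (HCl, MeOH, 40 °C) to give 3-geranyl-2,4-dihydroxybenzaldehyde F5, and the C4 hydroxyl alone is etherified (MOMCl, K2CO3, acetone). The selectivity is then sought in a protection, where the hydrogen bond to the aldehyde makes the C2 hydroxyl much the poorer nucleophile, and no longer in a deprotection.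

**Step 6.** Proton transfer from the acidic product may consume the dianion and stall the acylation, and any free amide base could attack the ester or metalate C3 of the benzofuran. Fallback, from 12 back to 15, with the roles of the partners reversed: Claisen condensation of 12 with the enolate of acetone (NaH, THF) gives 1-[7-geranyl-6-(methoxymethoxy)benzofuran-2-yl]butane-1,3-dione F6. Its dianion (LiN(i-Pr)2, 2 equiv) is then acylated at the terminal methyl carbon with N-methoxy-N-methylacetamide to give 15.

**Step 8.** Protonation of the C2'=C3' olefin with capture by the freed C6 hydroxyl (chroman closure) and attack of the methoxymethyl cation on the very electron-rich ring C are the likely losses. Fallback, from 12 to 18, which moves the acid step to a stage where ring C does not yet exist and the phenol is deactivated by conjugation with the ester: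
- The acetal of 12 is cleaved (HCl, MeOH) to ethyl 7-geranyl-6-hydroxybenzofuran-2-carboxylate F7.
- The phenol is allylated (allyl bromide, K2CO3, acetone) to ethyl 6-(allyloxy)-7-geranylbenzofuran-2-carboxylate F8.
- The conditions of step 6 give 1-[6-(allyloxy)-7-geranylbenzofuran-2-yl]hexane-1,3,5-trione F9.
- The conditions of step 7 give 5-[6-(allyloxy)-7-geranylbenzofuran-2-yl]benzene-1,3-diol F10.
- Allyl transfer to morpholine with catalytic Pd(PPh3)4 (THF, rt) under neutral conditions frees 18; the trisubstituted olefins of the chain do not form allyl complexes under these conditions.

## Further compounds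

F1 | step 7 | 7-[7-geranyl-6-(methoxymethoxy)benzofuran-2-yl]-3,5,7-trioxoheptanoic acid | CC(C)=CCC/C(C)=C/Cc1c(OCOC)ccc2cc(C(=O)CC(=O)CC(=O)CC(O)=O)oc12
F2 | step 7 | 6-[7-geranyl-6-(methoxymethoxy)benzofuran-2-yl]-2,4-dihydroxybenzoic acid | CC(C)=CCC/C(C)=C/Cc1c(OCOC)ccc2cc(-c3cc(O)cc(O)c3C(O)=O)oc12
F3 | step 3 | 1-bromo-2,4-bis(methoxymethoxy)benzene | COCOc1ccc(Br)c(OCOC)c1
F4 | step 3 | 1-bromo-3-geranyl-2,4-bis(methoxymethoxy)benzene | CC(C)=CCC/C(C)=C/Cc1c(OCOC)ccc(Br)c1OCOC
F5 | step 4 | 3-geranyl-2,4-dihydroxybenzaldehyde | CC(C)=CCC/C(C)=C/Cc1c(O)ccc(C=O)c1O
F6 | step 6 | 1-[7-geranyl-6-(methoxymethoxy)benzofuran-2-yl]butane-1,3-dione | CC(C)=CCC/C(C)=C/Cc1c(OCOC)ccc2cc(C(=O)CC(C)=O)oc12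
F7 | step 8 | ethyl 7-geranyl-6-hydroxybenzofuran-2-carboxylate | CC(C)=CCC/C(C)=C/Cc1c(O)ccc2cc(C(=O)OCC)oc12
F8 | step 8 | ethyl 6-(allyloxy)-7-geranylbenzofuran-2-carboxylate | CC(C)=CCC/C(C)=C/Cc1c(OCC=C)ccc2cc(C(=O)OCC)oc12
F9 | step 8 | 1-[6-(allyloxy)-7-geranylbenzofuran-2-yl]hexane-1,3,5-trione | CC(C)=CCC/C(C)=C/Cc1c(OCC=C)ccc2cc(C(=O)CC(=O)CC(C)=O)oc12
F10 | step 8 | 5-[6-(allyloxy)-7-geranylbenzofuran-2-yl]benzene-1,3-diol | CC(C)=CCC/C(C)=C/Cc1c(OCC=C)ccc2cc(-c3cc(O)cc(O)c3)oc12
A1 | alternative 1 | tris(tert-butyldimethylsilyl) ether of mulberrofuran L | CC(C)=CCC/C(C)=C/Cc1c(O[Si](C)(C)C(C)(C)C)ccc2cc(-c3cc(O[Si](C)(C)C(C)(C)C)cc(O[Si](C)(C)C(C)(C)C)c3)oc12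
A2 | alternative 1 | {2-[3,5-bis(tert-butyldimethylsilyloxy)benzoyloxy]-4-(tert-butyldimethylsilyloxy)-3-geranylbenzyl}triphenylphosphonium bromide | CC(C)=CCC/C(C)=C/Cc1c(O[Si](C)(C)C(C)(C)C)ccc(C[P+](c2ccccc2)(c2ccccc2)c2ccccc2)c1OC(=O)c1cc(O[Si](C)(C)C(C)(C)C)cc(O[Si](C)(C)C(C)(C)C)c1.[Br-]
A3 | alternative 2 | 2-{[3,5-bis(triisopropylsilyloxy)phenyl]ethynyl}-6-geranyl-5-(triisopropylsilyloxy)phenol | CC(C)=CCC/C(C)=C/Cc1c(O)c(C#Cc2cc(O[Si](C(C)C)(C(C)C)C(C)C)cc(O[Si](C(C)C)(C(C)C)C(C)C)c2)ccc1O[Si](C(C)C)(C(C)C)C(C)C
A4 | alternative 2 | (3E)-6-[3,5-bis(triisopropylsilyloxy)phenyl]-1-diazohex-3-en-5-yn-2-one | [N-]=[N+]=CC(=O)/C=C/C#Cc1cc(O[Si](C(C)C)(C(C)C)C(C)C)cc(O[Si](C(C)C)(C(C)C)C(C)C)c1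
A5 | alternative 2 | {[(4E)-5,9-dimethyldeca-4,8-dien-1-yn-1-yl]oxy}triisopropylsilane | CC(C)=CCC/C(C)=C/CC#CO[Si](C(C)C)(C(C)C)C(C)C
A6 | alternative 3 | 2-[3,5-bis(tert-butyldimethylsilyloxy)phenyl]-7-geranylbenzofuran-6-ol | CC(C)=CCC/C(C)=C/Cc1c(O)ccc2cc(-c3cc(O[Si](C)(C)C(C)(C)C)cc(O[Si](C)(C)C(C)(C)C)c3)oc12
A7 | alternative 3 | (1E,6E)-4-{5-[3,5-bis(tert-butyldimethylsilyloxy)phenyl]furan-2-yl}-1-(dimethylamino)-7,11-dimethyldodeca-1,6,10-trien-3-one (racemic at C4) | CN(C)/C=C/C(=O)C(C/C=C(\C)CCC=C(C)C)c1ccc(-c2cc(O[Si](C)(C)C(C)(C)C)cc(O[Si](C)(C)C(C)(C)C)c2)o1
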